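## Retrosynthetic overview

1. Tatanan B is cut across two ring bonds, C9–C10 and C11–C6. These are the last two C–C bonds of the acid-triggered trimerisation of asarone. The precursors are a "dimer" benzylic alcohol, ArCH(Et)–CH(Me)–CH(OH)Ar, and (E)-asarone.
2. Ring order: no ring is made before the last step. The cyclohexane ring closes there, and the same bond (ipso attack) turns ring A into the spiro-dienone after loss of one O-methyl group.
3. The dimer alcohol comes from 2,4,5-trimethoxyphenyllithium and an α-methyl-β-aryl pentenal, followed by vinyl → ethyl reduction.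
4. The pentenal carries C7 and C8 of the target. It comes from a racemic aryl vinyl carbinol and propanal by iridium/amine dual catalysis; the carbinol comes from 2,4,5-trimethoxybenzaldehyde and vinylmagnesium bromide.

Assumptions:
- The target is the compound defined by the SMILES, (6S,7R,8S,9S,10R,11R)-7-ethyl-1,4-dimethoxy-8,10-dimethyl-9,11-bis(2,4,5-trimethoxyphenyl)spiro[5.5]undeca-1,4-dien-3-one. The SMILES does not fix the rotamer about the hindered C11–aryl bond; if two slowly interconverting rotamers form, they are separated and the unwanted one is equilibrated by heating.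
- The (S) antipode of the iridium ligand is taken to give the (3R) centre of the step 2 product. This sense of induction is not derived here; ligand and amine act independently, so the (R) ligand is used if a pilot run shows the opposite sense.

Labels: ring A is the aryl on C3 of the dimer alcohol (it becomes the dienone), ring B is the aryl on its C1, and ring C is the aryl of asarone. Product numbering: C6 is the spiro carbon, then C7 (Et), C8 (Me), C9 (ring B), C10 (Me), C11 (ring C).

## Route

Step 1
Reactants: 1 2,4,5-trimethoxybenzaldehyde; 2 vinylmagnesium bromide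
Product: 3 rac-1-(2,4,5-trimethoxyphenyl)prop-2-en-1-ol
Conditions: vinylmagnesium bromide (1.2 equiv), THF, 0 °C; then H2O; chromatography on Et3N-washed silica
Reagents that add atoms: vinylmagnesium bromide 2, C=C[Mg]Br
Why: Grignard 1,2-addition of a vinyl nucleophile to an aryl aldehyde; the carbinol centre is left racemic on purpose because step 2 is enantioconvergent.

Step 2
Reactants: 3 rac-1-(2,4,5-trimethoxyphenyl)prop-2-en-1-ol; 4 propanal
Product: 5 (2S,3R)-2-methyl-3-(2,4,5-trimethoxyphenyl)pent-4-enal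
Conditions: propanal (3 equiv), [Ir(cod)Cl]2 (3 mol%), (S)-4-(5H-dibenzo[b,f]azepin-5-yl)dinaphtho[2,1-d:1',2'-f][1,3,2]dioxaphosphepine (12 mol%), (R)-2-{bis[3,5-bis(trifluoromethyl)phenyl][(trimethylsilyl)oxy]methyl}pyrrolidine (15 mol%), (MeO)2P(O)OH (5 mol%), ClCH2CH2Cl, 25 °C
Reagents that add atoms: propanal 4, CCC=O
Why: Stereodivergent iridium/amine dual-catalysed α-allylation of an aldehyde, in which both enantiomers of 3 ionise to one catalyst-bound allyl cation whose face is chosen by the phosphoramidite ligand (sets C3, R) while the catalyst-bound (R)-prolinol enamine of propanal exposes one face of its α-carbon (sets C2, S); electron-rich ortho-alkoxyaryl vinyl carbinols are known substrates of this reaction type.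

Step 3
Reactants: 5 (2S,3R)-2-methyl-3-(2,4,5-trimethoxyphenyl)pent-4-enal; 6 1-bromo-2,4,5-trimethoxybenzene
Product: 8 (2S,3R)-2-methyl-1,3-bis(2,4,5-trimethoxyphenyl)pent-4-en-1-ol (C1 epimer mixture), via (2,4,5-trimethoxyphenyl)lithium 7 (not isolated)
Conditions: 6 (1.3 equiv), n-BuLi (1.25 equiv), THF, −78 °C, 30 min; then 5, −78 °C, 1 h; then H2O
Reagents that add atoms: 1-bromo-2,4,5-trimethoxybenzene 6, COc1cc(OC)c(Br)cc1OC (its aryl group, delivered as 7)
Why: Bromine–lithium exchange followed by 1,2-addition of the aryllithium to the aldehyde at −78 °C, which is faster than enolisation so C2 is kept; the new carbinol centre forms as a mixture, which is harmless because it is ionised in step 5.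

Step 4
Reactants: 8 (2S,3R)-2-methyl-1,3-bis(2,4,5-trimethoxyphenyl)pent-4-en-1-ol
Product: 9 (2S,3R)-2-methyl-1,3-bis(2,4,5-trimethoxyphenyl)pentan-1-ol (C1 epimer mixture)
Conditions: H2 (1 atm), RhCl(PPh3)3 (5 mol%), benzene/EtOH 1:1, 25 °C
Reagents that add atoms: none
Why: Homogeneous hydrogenation with RhCl(PPh3)3 reduces only the monosubstituted alkene and, unlike Pd/C, does not hydrogenolyse the very electron-rich benzylic C–O bond; no stereocentre is touched.

Step 5
Reactants: 9 (2S,3R)-2-methyl-1,3-bis(2,4,5-trimethoxyphenyl)pentan-1-ol; 10 α-asarone [(E)-1,2,4-trimethoxy-5-(prop-1-en-1-yl)benzene]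
Product: 15 tatanan B, via benzylic cation 11 (not isolated), via trimeric benzylic cation 12 (not isolated), via spiro oxocarbenium ion 13 (not isolated), via methyl hemiketal 14 (not isolated)
Conditions: 10 (3 equiv), Ca(NTf2)2 (5 mol%), n-Bu4NPF6 (5 mol%), CH2Cl2/(CF3)2CHOH 4:1, −20 → 0 °C, 9 added over 2 h; then aq NaHCO3
Reagents that add atoms: α-asarone 10, C/C=C/c1cc(OC)c(OC)cc1OC; water, O (hydrolyses 13; the same amount is set free when 9 ionises)
Why: Proposed new method: the acid ionises the benzylic alcohol 9 to cation 11 far more easily than it protonates 10, and the β-carbon of 10 adds to 11 in an open transition state anti to the CH(Et)Ar group with the C2–H in the cation plane (Felkin–Anh/allylic-strain control, setting C9 cis to the C8 methyl); the new cation 12 is then attacked by the ipso carbon of ring A (para and ortho to OMe, six-membered ring) through a chair with C10-Me and C11-aryl equatorial, which gives the trans C10/C11 pattern of the E-alkene, whereas the C10 epimer would need a 1,3-diaxial Me/Me contact and so reverts or is lost; ring A turns its C–H edge rather than its C–OMe edge toward the axial C8 methyl (setting C6), and oxocarbenium 13 is hydrolysed through hemiketal 14 with loss of methanol; the closest known reaction types are the acid-catalysed dimerisation of propenylbenzenes, dehydrative formal cycloadditions of benzylic alcohols with styrenes (cation–olefin addition then Friedel–Crafts closure), and ipso-Friedel–Crafts spirocyclisations of para-methoxyaryl groups to spirocyclohexadienones with loss of the methyl group.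

Atom mapping for step 5: C3, C2 and C1 of 9 become C7, C8 and C9; the β- and α-carbons of 10 become C10 and C11; the ipso carbon of ring A becomes C6.

## Compound list

1 | 2,4,5-trimethoxybenzaldehyde | COc1cc(OC)c(C=O)cc1OC | starting material
2 | vinylmagnesium bromide | C=C[Mg]Br | starting material
3 | rac-1-(2,4,5-trimethoxyphenyl)prop-2-en-1-ol | C=CC(O)c1cc(OC)c(OC)cc1OC | intermediate
4 | propanal | CCC=O | starting material
5 | (2S,3R)-2-methyl-3-(2,4,5-trimethoxyphenyl)pent-4-enal | C=C[C@@H](c1cc(OC)c(OC)cc1OC)[C@H](C)C=O | intermediate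
6 | 1-bromo-2,4,5-trimethoxybenzene | COc1cc(OC)c(Br)cc1OC | starting material
7 | (2,4,5-trimethoxyphenyl)lithium | [Li]c1cc(OC)c(OC)cc1OC | intermediate (not isolated)
8 | (2S,3R)-2-methyl-1,3-bis(2,4,5-trimethoxyphenyl)pent-4-en-1-ol, C1 epimer mixture | C=C[C@@H](c1cc(OC)c(OC)cc1OC)[C@H](C)C(O)c1cc(OC)c(OC)cc1OC | intermediate
9 | (2S,3R)-2-methyl-1,3-bis(2,4,5-trimethoxyphenyl)pentan-1-ol, C1 epimer mixture | CC[C@@H](c1cc(OC)c(OC)cc1OC)[C@H](C)C(O)c1cc(OC)c(OC)cc1OC | intermediate
10 | α-asarone, (E)-1,2,4-trimethoxy-5-(prop-1-en-1-yl)benzene | C/C=C/c1cc(OC)c(OC)cc1OC | starting material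
11 | benzylic cation from 9 (cation at C1; C2 and C3 configured as in 9) | CC[C@@H](c1cc(OC)c(OC)cc1OC)[C@H](C)[CH+]c1cc(OC)c(OC)cc1OC | intermediate (not isolated)
12 | trimeric benzylic cation (cation at the former α-carbon of 10; four centres configured as in 15) | CC[C@@H](c1cc(OC)c(OC)cc1OC)[C@H](C)[C@H](c1cc(OC)c(OC)cc1OC)[C@@H](C)[CH+]c1cc(OC)c(OC)cc1OC | intermediate (not isolated)
13 | spirocyclic O-methyl oxocarbenium ion of 15 | CC[C@@H]1[C@H](C)[C@H](c2cc(OC)c(OC)cc2OC)[C@@H](C)[C@H](c2cc(OC)c(OC)cc2OC)[C@]12C=C(OC)C(=[O+]C)C=C2OC | intermediate (not isolated)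
14 | methyl hemiketal of 15 (3-hydroxy-3-methoxy; either configuration at C3) | CC[C@@H]1[C@H](C)[C@H](c2cc(OC)c(OC)cc2OC)[C@@H](C)[C@H](c2cc(OC)c(OC)cc2OC)[C@]12C=C(OC)C(O)(OC)C=C2OC | intermediate (not isolated)
15 | tatanan B, (6S,7R,8S,9S,10R,11R)-7-ethyl-1,4-dimethoxy-8,10-dimethyl-9,11-bis(2,4,5-trimethoxyphenyl)spiro[5.5]undeca-1,4-dien-3-one | CC[C@@H]1[C@H](C)[C@H](c2cc(OC)c(OC)cc2OC)[C@@H](C)[C@H](c2cc(OC)c(OC)cc2OC)[C@]12C=C(OC)C(=O)C=C2OC | target

## Step count and risks

Total step count: 5. Longest linear sequence: 5 steps (1 → 3 → 5 → 8 → 9 → 15).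

**Step 5 (highest risk).** Cation 11 can close onto ring A to an indane before 10 arrives. Asarone 10 can oligomerise, and cation 12 can pick up more 10. Loss of the C2 proton from 11 and reprotonation would scramble C8. The facial selectivities are predicted, not demonstrated.

Fallback: the two bond formations are separated. Setting out from 9, cation 11 is made as before but is trapped by the silyl enol ether (Z)-trimethyl{[1-(2,4,5-trimethoxyphenyl)prop-1-en-1-yl]oxy}silane F1, prepared from commercial 1-(2,4,5-trimethoxyphenyl)propan-1-one with Me3SiOTf and Et3N. F1 is a stronger nucleophile than 10 and cannot oligomerise. The product is the ketone (2R,3S,4S,5R)-2,4-dimethyl-1,3,5-tris(2,4,5-trimethoxyphenyl)heptan-1-one F2, formed under the same Felkin control at C3; its C2 is epimerisable, so the wrong epimer is recycled with DBU. NaBH4 reduces F2 to (2R,3S,4S,5R)-2,4-dimethyl-1,3,5-tris(2,4,5-trimethoxyphenyl)heptan-1-ol F3. Ionisation of F3 with the acid system of step 5, with no alkene partner present, gives cation 12, where the fallback comes back to the route and closes to 15 by ipso attack and demethylation.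

**Step 2.** The very electron-rich alcohol 3 may ionise without the iridium catalyst (racemic C3, linear products), and the dr may be low.

Fallback: both centres are set with an auxiliary. Setting out from 6, magnesium insertion gives (2,4,5-trimethoxyphenyl)magnesium bromide F4. With CuBr·SMe2 in THF at −20 °C it adds to (4S)-3-[(2E)-pent-2-enoyl]-4-phenyl-1,3-oxazolidin-2-one F5, made from (E)-pent-2-enoic acid, PivCl, Et3N, LiCl and (S)-4-phenyl-1,3-oxazolidin-2-one. Addition occurs anti to the phenyl group of the chelated imide and gives (4S)-3-[(3R)-3-(2,4,5-trimethoxyphenyl)pentanoyl]-4-phenyl-1,3-oxazolidin-2-one F6, with the ethyl group already in place. NaN(SiMe3)2 and MeI methylate the chelated Z-enolate anti to the phenyl group to give (4S)-3-[(2S,3R)-2-methyl-3-(2,4,5-trimethoxyphenyl)pentanoyl]-4-phenyl-1,3-oxazolidin-2-one F7. LiBH4 gives (2S,3R)-2-methyl-3-(2,4,5-trimethoxyphenyl)pentan-1-ol F8, and Dess–Martin oxidation gives (2S,3R)-2-methyl-3-(2,4,5-trimethoxyphenyl)pentanal F9. F9 takes up aryllithium 7 as in step 3 and the fallback comes back to the route at 9; steps 1, 2 and 4 are then not needed.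

**Step 3.** The aryllithium may enolise 5 and erode C2, and 5 itself is configurationally labile on handling.

Fallback: the aldehyde is taken out of play before the aryl group is added. Setting out from 5, Pinnick oxidation (NaClO2, NaH2PO4, 2-methylbut-2-ene) gives the configurationally robust (2S,3R)-2-methyl-3-(2,4,5-trimethoxyphenyl)pent-4-enoic acid F10. EDC and MeNHOMe·HCl give (2S,3R)-N-methoxy-N,2-dimethyl-3-(2,4,5-trimethoxyphenyl)pent-4-enamide F11. Aryllithium 7 adds to F11 through a stable chelated tetrahedral intermediate, without α-deprotonation, to give (2S,3R)-2-methyl-1,3-bis(2,4,5-trimethoxyphenyl)pent-4-en-1-one F12. NaBH4 reduces F12 and the fallback comes back to the route at 8.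

## Further compounds

F1 | step 5 | (Z)-trimethyl{[1-(2,4,5-trimethoxyphenyl)prop-1-en-1-yl]oxy}silane | C/C=C(\O[Si](C)(C)C)c1cc(OC)c(OC)cc1OC
F2 | step 5 | (2R,3S,4S,5R)-2,4-dimethyl-1,3,5-tris(2,4,5-trimethoxyphenyl)heptan-1-one | CC[C@@H](c1cc(OC)c(OC)cc1OC)[C@H](C)[C@H](c1cc(OC)c(OC)cc1OC)[C@@H](C)C(=O)c1cc(OC)c(OC)cc1OC
F3 | step 5 | (2R,3S,4S,5R)-2,4-dimethyl-1,3,5-tris(2,4,5-trimethoxyphenyl)heptan-1-ol, C1 epimer mixture | CC[C@@H](c1cc(OC)c(OC)cc1OC)[C@H](C)[C@H](c1cc(OC)c(OC)cc1OC)[C@@H](C)C(O)c1cc(OC)c(OC)cc1OC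
F4 | step 2 | (2,4,5-trimethoxyphenyl)magnesium bromide | COc1cc(OC)c([Mg]Br)cc1OC
F5 | step 2 | (4S)-3-[(2E)-pent-2-enoyl]-4-phenyl-1,3-oxazolidin-2-one | CC/C=C/C(=O)N1[C@@H](c2ccccc2)COC1=O
F6 | step 2 | (4S)-3-[(3R)-3-(2,4,5-trimethoxyphenyl)pentanoyl]-4-phenyl-1,3-oxazolidin-2-one | CC[C@@H](c1cc(OC)c(OC)cc1OC)CC(=O)N1[C@@H](c2ccccc2)COC1=O
F7 | step 2 | (4S)-3-[(2S,3R)-2-methyl-3-(2,4,5-trimethoxyphenyl)pentanoyl]-4-phenyl-1,3-oxazolidin-2-one | CC[C@@H](c1cc(OC)c(OC)cc1OC)[C@H](C)C(=O)N1[C@@H](c2ccccc2)COC1=O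
F8 | step 2 | (2S,3R)-2-methyl-3-(2,4,5-trimethoxyphenyl)pentan-1-ol | CC[C@@H](c1cc(OC)c(OC)cc1OC)[C@H](C)CO
F9 | step 2 | (2S,3R)-2-methyl-3-(2,4,5-trimethoxyphenyl)pentanal | CC[C@@H](c1cc(OC)c(OC)cc1OC)[C@H](C)C=O
F10 | step 3 | (2S,3R)-2-methyl-3-(2,4,5-trimethoxyphenyl)pent-4-enoic acid | C=C[C@@H](c1cc(OC)c(OC)cc1OC)[C@H](C)C(=O)O
F11 | step 3 | (2S,3R)-N-methoxy-N,2-dimethyl-3-(2,4,5-trimethoxyphenyl)pent-4-enamide | C=C[C@@H](c1cc(OC)c(OC)cc1OC)[C@H](C)C(=O)N(C)OC
F12 | step 3 | (2S,3R)-2-methyl-1,3-bis(2,4,5-trimethoxyphenyl)pent-4-en-1-one | C=C[C@@H](c1cc(OC)c(OC)cc1OC)[C@H](C)C(=O)c1cc(OC)c(OC)cc1OC
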